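At 5.0 h we read how much target stands in each of these flasks, so we ask first how much partner a flask can actually use.

| flask | starting material | partner | second substrate | third substrate | protic impurity | temperature | remark | time |
|---|---|---|---|---|---|---|---|---|
| south-east | 0.058 M | 0.14 M (fed, over 1.0 h) | 0.116 M | 0.058 M | 0.0116 M | 95 °C | run made earlier |  |
| south-west | 0.058 M | 0.30 M (fed, over 1.0 h) | 0.116 M | 0.058 M | 0.0116 M | 110 °C | run made earlier |  |
| west | 0.058 M | 0.104 M (fed, over 1.0 h) | 0.116 M | 0.058 M | 0.012 M | 95 °C | run made earlier |  |
| autumn | 0.058 M | 0.200 M (fed, over 1.0 h) | 0.116 M | 0.0580 M | 0.0116 M | 110 °C |  | 5.0 h |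
| spring | 0.25 M | 0.104 M (fed, over 1.0 h) | 0.116 M | 0.0400 M | 0.0116 M | 110 °C |  | 5.0 h |
| winter | 0.058 M | 0.104 M (fed, over 1.0 h) | 0.116 M | 0.0580 M | 0.0116 M | 110 °C |  | 5.0 h |
| noon | 0.058 M | 0.104 M (fed, over 1.0 h) | 0.116 M | 0.120 M | 0.00400 M | 110 °C |  | 5.0 h |
| dawn | 0.058 M | 0.104 M (fed, over 1.0 h) | 0.116 M | 0.0580 M | 0.0200 M | 110 °C |  | 5.0 h |

- south-east (time / h: target / %): 1.33: 6.0; 3.00: 15.8; 4.00: 20.7; 5.00: 24.4
- south-west (time / h: target / %): 0.200: 1.1; 0.500: 6.0; 1.00: 21.1; 2.50: 56.1
- west (time / h: target / %): 0.417: 1.0; 1.00: 2.6; 2.00: 7.5; 5.00: 17.7

(scatter of a reading: 0.3 percentage points)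

- ranking by amount of target, in percent of the starting material charged, from high to low, at 5.0 h (autumn / spring / winter / noon / dawn)
- the amount of target, in percent of the starting material charged of the flask you put first, at 5.0 h
- the amount of target, in percent of the starting material charged of the flask you put last, at 5.0 h

Take the last rows of south-east and west, both at 5.00 h. Counted as first-order lifetimes of starting material, ln(1/(1 − yield)), south-east has run 1.44 times as far as west. The partner charges stand at only 1.35, but once the protic impurity is subtracted from each they stand at 1.40, which is closer. We therefore reckon that the impurity takes its share of partner and the rest is usable.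

Our quantity is the usable equivalents: partner charge less protic impurity, over starting material charged. Spring has 0.370, autumn 3.25, noon 1.72, winter 1.59 and dawn 1.45. Our order follows these: autumn, noon, winter, dawn, spring. The weak point is noon, since no run varied the third substrate.

Is spring's partner used up in time? During a steady feed the flask holds on average half the charge, so the south-west row at 1.00 h gives a rate constant of 1.64 L mol⁻¹ h⁻¹. Against spring's starting material, partner then has a half-life of 1.69 h, shorter than the 4.00 h after the feed. Partner is spring's limiting reagent, and its target stays under 37.0%.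

The forecast gives autumn > winter > dawn > noon > spring, with 60% first and 25% last, and says of the untested settings: “I assume both consume partner”. Its cap for spring, 42%, stands above ours, and it puts dawn above noon where we put noon above dawn.

The flasks give autumn > noon > winter > dawn > spring, from 60.2% in autumn to 21.9% in spring, with noon at 35.3% and dawn at 30.8%.

    starting material + partner → target (k = 1.90 L mol⁻¹ h⁻¹, Ea = 89.0 kJ mol⁻¹)
    third substrate + partner → third product (k = 0.200 L mol⁻¹ h⁻¹, Ea = 89.0 kJ mol⁻¹)
    partner + protic impurity → quenched reagent (k = 76.0 L mol⁻¹ h⁻¹, Ea = 68.0 kJ mol⁻¹)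
    second substrate + partner → second product (k = 2.40 L mol⁻¹ h⁻¹, Ea = 101 kJ mol⁻¹)
    (constants at 110 °C)

Spring ends below its ceiling of 37.0%, with 5.3% of its partner left at 5.00 h. At that time partner goes into target 1.8 times as fast as into second product, of which spring then holds 0.0311 M.

A neighbour of spring charged with 0.026 M of partner counts 0.0576 usable equivalents by the same subtraction, an estimate that takes off the whole protic impurity. Its computed target is 4.07%, with 1.2% of its partner and 19% of its protic impurity left, so the subtraction took off more than the 0.00940 M of quenched reagent that stands there.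

The earlier runs and the new flask were generated by integration for substances that don't exist, noise included.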